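The readings were computed for substances that don't exist, noise included.

Amounts came first: I wanted the amount of substrate a flask could couple in 30 min.

| flask | substrate | coupling partner | transfer agent | initiator | remark | time |
|---|---|---|---|---|---|---|
| south | 0.014 M | 0.055 M | 2.5 mM | 0.50 mM | run made earlier |  |
| north | 0.082 M | 0.055 M | 2.5 mM | 0.50 mM | run made earlier |  |
| Wednesday's | 0.025 M | 0.0550 M | 2.50 mM | 0.50 mM |  | 30 min |
| Thursday's | 0.050 M | 0.0550 M | 2.50 mM | 0.50 mM |  | 30 min |
| Saturday's | 0.10 M | 0.0550 M | 2.50 mM | 0.50 mM |  | 30 min |

| run | time / min | target / % | substrate / % |
|---|---|---|---|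
| south | 4.00 | 78.3 | 20.4 |
| south | 8.00 | 97.7 | 1.3 |
| south | 12.0 | 98.4 | 0 |
| south | 15.0 | 97.9 | 0 |
| south | 20.0 | 98.4 | 0 |
| south | 25.0 | 98.9 | 0.5 |
| south | 30.0 | 98.0 | 0.4 |
| north | 1.50 | 6.6 | 93.2 |
| north | 5.00 | 18.5 | 80.1 |
| north | 8.00 | 25.4 | 71.0 |
| north | 12.0 | 31.7 | 62.6 |
| north | 20.0 | 38.6 | 50.0 |
| north | 25.0 | 41.6 | 44.3 |
| north | 30.0 | 42.9 | 40.4 |

(standard deviation of a reading: 0.3 percentage points)

- percentages count the substrate that a species holds: one side product B counts as two
- candidate steps: coupling partner + first chain carrier -> target + second chain carrier; 2 idle radical -> ended radicals; transfer agent + first chain carrier -> side product A + idle radical; substrate + target -> side product B; 2 second chain carrier -> ended chains; substrate + initiating radical -> capped initiator + first chain carrier; substrate + second chain carrier -> released group + first chain carrier; initiator -> 2 initiating radical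
- "hardly changes" means that all values lie within two and a half points (for a concentration: within two and a half percent of the largest)

* [target] at the end for Wednesday's, Thursday's, Saturday's, in this order
* how that number moves from the first to the last of them (hardly changes / rises, then falls / falls, then rises / falls all the way / rises all the way)

Each coupling took one substrate and one coupling partner and gave one target. Each side product B then took one target and one more substrate. I counted the share missing from north, 16.7%, as side product B. The coupling budget, the target standing plus the target turned into side product B, then read 0.0420 M in north at 30.0 min. That is a mean rate of 0.00140 M min⁻¹.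

I followed the curve behind that mean. In the first instants initiator split, initiating radical met substrate, and the chain started. North coupled 0.00366 M min⁻¹ up to 1.50 min, faster than the mean. In the middle, south read 0.00276 M min⁻¹ up to 4.00 min and north 0.00315 M min⁻¹ up to 5.00 min, although north held 5.86 times the substrate. So I carried the budget across charges of substrate, with the other charges as in north. Late on, north coupled 0.00213 M between 25.0 min and 30.0 min.

Wednesday's charge lay below the budget, which makes substrate the limiting reagent there. South showed that end: its substrate read 0% at 12.0 min, and its target read 98.0% at 30.0 min. Thursday's and Saturday's charges lay above the budget, so I expected each to couple the budget and lose some target to side product B. North's missing share came to 0.00685 M of target turned into side product B, and the mean of its first and last [substrate] was 0.0576 M. Scaling that loss by each flask's mean [substrate], I reckoned 0.0386 M of target for Thursday's and 0.0326 M for Saturday's.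

The forecast gave 0.0242 M, 0.039 M and 0.033 M, so rises, then falls, with a partner use that “caps the product”.

The flasks gave 0.0243 M, 0.0390 M and 0.0328 M: rises, then falls.

    coupling partner + first chain carrier → target + second chain carrier (k = 4.10 × 10⁵ M⁻¹ s⁻¹)
    2 idle radical → ended radicals (k = 4.50 × 10⁸ M⁻¹ s⁻¹)
    transfer agent + first chain carrier → side product A + idle radical (kL = 1.00 × 10⁵ M⁻¹ s⁻¹)
    substrate + target → side product B (k = 0.190 M⁻¹ min⁻¹)
    2 second chain carrier → ended chains (k = 5.50 × 10⁶ M⁻¹ s⁻¹)
    substrate + initiating radical → capped initiator + first chain carrier (k = 1.40 × 10⁶ M⁻¹ s⁻¹)
    substrate + second chain carrier → released group + first chain carrier (k = 68000 M⁻¹ s⁻¹)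
    initiator → 2 initiating radical (k = 0.0430 min⁻¹)

The row turned at 0.045 M of substrate, beside the budget of 0.0420 M. For Saturday's flask, I reckoned 0.00920 M of side product B as the budget less the target. Taking the budget and that amount from the charge gave a reckoned 48.7% of the substrate. Saturday's flask held 49.1% at the end.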